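**Plan**

- Retrosynthetic cuts: C9'–C10' (prenyl unit removed as a sulfone-stabilised allyl anion from an (S)-2-methyl acid derivative); the C9' acid and C7'=C8' traced back to the terminal isopropylidene group of a farnesyl chain; C3–C4 of ring B (ring-closing metathesis, C3=C4 reduced afterwards); O1–C2 (allylic etherification of a 2-formylphenol with (E,E)-farnesyl methyl carbonate).
- Forward order: ring A building block (silylation and ortho-formylation of methylhydroquinone) → O1–C2 ether carrying the whole C1'–C8' chain → aryl vinyl group → ring B closed at C3=C4 → C3=C4 reduced → chain end oxidised to the C9' acid → C7'=C8' hydrogenated → C9'–C10' bond to the prenyl unit → desilylation.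
- Stereochemistry: C2 (R) by ligand control in the palladium-catalysed etherification (step 4); C8' (S) by ligand control in the ruthenium-catalysed hydrogenation (step 10); the E-C3'=C4' alkene comes unchanged from farnesol.
- Enabling feature: ring B has its only stereocentre at the ether carbon C2, and C3 and C4 are unsubstituted carbons between C2 and C4a of ring A, so C3 and C4 can be the two alkene carbons joined by metathesis of a C2-vinyl and an aryl vinyl group.

Key step: step 6

Remarks before the steps: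
- Locants: chroman O1, C2, C3, C4, C4a, C5–C8, C8a (arene = ring A, pyran = ring B); side chain C1'–C13' counted from C2.
- Assumption: the (R,R)-ligand in step 4 and the (S)-ligand in step 10 are taken to be the enantiomers that lead to 2R and 8'S (step 10 by analogy with simple (E)-2-methyl-2-alkenoic acids). Each sense is to be confirmed on the first run, and the mirror-image ligand used if required.

**Route**

Step 1
Reactants: 1 2-methylhydroquinone
Product: 2 2-methyl-4-(triisopropylsilyloxy)phenol
Conditions: TIPSCl (1.0 equiv), imidazole, DMF, 0 °C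
Reagents that add atoms: chlorotriisopropylsilane (TIPSCl), CC(C)[Si](Cl)(C(C)C)C(C)C
Why: Silylation with the bulky chlorosilane should occur at the 4-hydroxyl, which has no ortho substituent, in preference to the hydroxyl next to the methyl group (steric differentiation of two phenols).

Step 2
Reactants: 2 2-methyl-4-(triisopropylsilyloxy)phenol
Product: 3 2-hydroxy-3-methyl-5-(triisopropylsilyloxy)benzaldehyde
Conditions: MgCl2, Et3N, paraformaldehyde, MeCN, reflux; aq. HCl work-up
Reagents that add atoms: paraformaldehyde (as formaldehyde), C=O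
Why: Magnesium-phenoxide-directed ortho-formylation (Casnati–Skattebøl reaction) brings formaldehyde to the only free position ortho to the free hydroxyl, and a second equivalent of formaldehyde oxidises the benzylic alkoxide to the aldehyde.

Step 3
Reactants: 4 (2E,6E)-farnesol
Product: 5 (2E,6E)-farnesyl methyl carbonate
Conditions: ClCO2Me, pyridine, CH2Cl2, 0 °C
Reagents that add atoms: methyl chloroformate, COC(=O)Cl
Why: Acylation of a primary allylic alcohol by a chloroformate, which leaves both E alkenes untouched.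

Step 4
Reactants: 3 2-hydroxy-3-methyl-5-(triisopropylsilyloxy)benzaldehyde; 5 (2E,6E)-farnesyl methyl carbonate
Product: 6 3-methyl-5-(triisopropylsilyloxy)-2-{[(3R,6E)-3,7,11-trimethyldodeca-1,6,10-trien-3-yl]oxy}benzaldehyde
Conditions: 3 (1.2 equiv), Pd2(dba)3·CHCl3 (2.5 mol%), (R,R)-DACH-phenyl ligand [(1R,2R)-N,N'-bis(2-diphenylphosphinobenzoyl)cyclohexane-1,2-diamine] (7.5 mol%), CH2Cl2 (0.05 M), rt
Reagents that add atoms: none
Why: Tsuji–Trost allylic etherification, in which zerovalent palladium ionises the carbonate to a 1,1-disubstituted π-allyl complex, the phenoxide formed by the released methoxide attacks the more substituted allyl terminus inside the chiral pocket of the diphosphine to give the branched tertiary ether, and the ligand decides which face of that terminus is attacked, so setting C2 as R.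

Step 5
Reactants: 6 3-methyl-5-(triisopropylsilyloxy)-2-{[(3R,6E)-3,7,11-trimethyldodeca-1,6,10-trien-3-yl]oxy}benzaldehyde
Product: 7 2-methyl-4-(triisopropylsilyloxy)-1-{[(3R,6E)-3,7,11-trimethyldodeca-1,6,10-trien-3-yl]oxy}-6-vinylbenzene
Conditions: Ph3PCH3Br, KN(SiMe3)2, THF, 0 °C → rt
Reagents that add atoms: methyltriphenylphosphonium bromide, C[P+](c1ccccc1)(c1ccccc1)c1ccccc1.[Br-]
Why: Wittig methylenation of an aromatic aldehyde by a non-stabilised ylide, in which the tertiary ether carbon has no acidic hydrogen and no bond to C2 is touched.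

Step 6
Reactants: 7 2-methyl-4-(triisopropylsilyloxy)-1-{[(3R,6E)-3,7,11-trimethyldodeca-1,6,10-trien-3-yl]oxy}-6-vinylbenzene
Product: 8 (2R)-2-[(3E)-4,8-dimethylnona-3,7-dien-1-yl]-2,8-dimethyl-6-(triisopropylsilyloxy)-2H-chromene
Conditions: second-generation Grubbs catalyst (H2IMes)(PCy3)Cl2Ru=CHPh (5 mol%), CH2Cl2 (0.005 M), 40 °C
Reagents that add atoms: none
Why: The ruthenium benzylidene (divalent ruthenium) exchanges its carbene with the unhindered aryl vinyl group, the aryl-substituted carbene adds in a [2+2] fashion across the vinyl group on C2, and cycloreversion of the ruthenacyclobutane forms C3=C4 and passes on a methylidene that leaves as ethylene. The closest known reaction type is the ring-closing metathesis of 2-vinylphenyl allyl ethers to 2H-chromenes, 2,2-disubstituted cases included. Ring B closes as a six-membered ring because the two terminal alkene carbons that become C4 and C3 are joined through C4a, C8a, O1 and C2, three of which the arene holds in a cisoid arrangement. No stereocentre is created, and C2, set in step 4, keeps its configuration because none of its four bonds takes part. The step needs chemoselectivity for the two monosubstituted alkenes over the two trisubstituted chain alkenes, which their substitution secures (they react far more slowly and could only close medium rings), and ring closure over intermolecular metathesis, which dilution, the ortho arrangement and the escape of ethylene secure.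

Step 7
Reactants: 8 (2R)-2-[(3E)-4,8-dimethylnona-3,7-dien-1-yl]-2,8-dimethyl-6-(triisopropylsilyloxy)-2H-chromene
Product: 9 (2R)-2-[(3E)-4,8-dimethylnona-3,7-dien-1-yl]-2,8-dimethyl-6-(triisopropylsilyloxy)chroman
Conditions: 2-nitrobenzenesulfonylhydrazide (excess, in portions), Et3N, CH2Cl2, rt
Reagents that add atoms: none
Why: Diimide reduction, in which concerted syn transfer of two hydrogens should be much faster at the cis-disubstituted C3=C4 than at the two trisubstituted chain alkenes.

Step 8
Reactants: 9 (2R)-2-[(3E)-4,8-dimethylnona-3,7-dien-1-yl]-2,8-dimethyl-6-(triisopropylsilyloxy)chroman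
Product: 11 (2E,6E)-9-[(2R)-2,8-dimethyl-6-(triisopropylsilyloxy)chroman-2-yl]-2,6-dimethylnona-2,6-dienal (C9' aldehyde), via E-allylic alcohol 10 (not isolated)
Conditions: SeO2 (cat.), t-BuOOH, salicylic acid (cat.), CH2Cl2, 0 °C → rt; then MnO2, CH2Cl2, rt
Reagents that add atoms: tert-butyl hydroperoxide (terminal oxygen source), CC(C)(C)OO; selenium dioxide (oxygen carrier), O=[Se]=O
Why: Selenium dioxide allylic oxidation (ene reaction, then [2,3]-sigmatropic shift) should attack the terminal isopropylidene group at its E-methyl, as is usual for polyprenyl chains, and MnO2 then takes the allylic alcohol to the E-enal.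

Step 9
Reactants: 11 (2E,6E)-9-[(2R)-2,8-dimethyl-6-(triisopropylsilyloxy)chroman-2-yl]-2,6-dimethylnona-2,6-dienal
Product: 12 (2E,6E)-9-[(2R)-2,8-dimethyl-6-(triisopropylsilyloxy)chroman-2-yl]-2,6-dimethylnona-2,6-dienoic acid
Conditions: NaClO2, NaH2PO4, 2-methyl-2-butene, t-BuOH/THF/H2O, 0 °C → rt
Reagents that add atoms: sodium chlorite, [Na+].[O-]Cl=O
Why: Pinnick oxidation of the enal by chlorous acid, with 2-methyl-2-butene trapping the hypochlorous acid so that the chain alkenes and the electron-rich arene are spared and the alkene geometry is kept.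

Step 10
Reactants: 12 (2E,6E)-9-[(2R)-2,8-dimethyl-6-(triisopropylsilyloxy)chroman-2-yl]-2,6-dimethylnona-2,6-dienoic acid
Product: 13 (2S,6E)-9-[(2R)-2,8-dimethyl-6-(triisopropylsilyloxy)chroman-2-yl]-2,6-dimethylnon-6-enoic acid
Conditions: H2 (2 atm), Ru(OAc)2[(S)-H8-BINAP] (1 mol%), MeOH/THF, 20 °C
Reagents that add atoms: none
Why: Carboxylate-directed asymmetric hydrogenation by a divalent ruthenium biaryl-diphosphine catalyst, in which the acid binds to ruthenium as carboxylate, hydrogen is delivered to one face of the conjugated C7'=C8' so that the ligand sets C8' as S, and the isolated C3'=C4' alkene, which cannot chelate, is left.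

Step 11
Reactants: 13 (2S,6E)-9-[(2R)-2,8-dimethyl-6-(triisopropylsilyloxy)chroman-2-yl]-2,6-dimethylnon-6-enoic acid
Product: 15 (2S,6E)-9-[(2R)-2,8-dimethyl-6-(triisopropylsilyloxy)chroman-2-yl]-N-methoxy-N,2,6-trimethylnon-6-enamide, via acyl imidazolide 14 (not isolated)
Conditions: 1,1'-carbonyldiimidazole, CH2Cl2, rt; then MeNH(OMe)·HCl, rt
Reagents that add atoms: N,O-dimethylhydroxylamine hydrochloride, CNOC.Cl
Why: Activation of the acid as its acyl imidazolide and aminolysis (Weinreb amide synthesis) under conditions too mild to epimerise C8'.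

Step 12
Reactants: 15 (2S,6E)-9-[(2R)-2,8-dimethyl-6-(triisopropylsilyloxy)chroman-2-yl]-N-methoxy-N,2,6-trimethylnon-6-enamide; 16 3-methylbut-2-enyl phenyl sulfone (commercial)
Product: 17 (2R)-2,8-dimethyl-2-[(3E,8S)-4,8,12-trimethyl-9-oxo-10-(phenylsulfonyl)trideca-3,11-dien-1-yl]-6-(triisopropylsilyloxy)chroman (mixture of C10' epimers)
Conditions: 16 (1.5 equiv), n-BuLi, THF, −78 °C; then 15, −78 → −30 °C; AcOH quench at −78 °C
Reagents that add atoms: none
Why: Acylation of a sulfone-stabilised allylic carbanion, which reacts at the carbon next to sulfur and so attaches the prenyl unit through C10' with C11'=C12' in place, while the chelated tetrahedral adduct of the Weinreb amide prevents over-addition and shields C8' from base.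

Step 13
Reactants: 17 (2R)-2,8-dimethyl-2-[(3E,8S)-4,8,12-trimethyl-9-oxo-10-(phenylsulfonyl)trideca-3,11-dien-1-yl]-6-(triisopropylsilyloxy)chroman
Product: 18 (2R)-2,8-dimethyl-2-[(3E,8S)-4,8,12-trimethyl-9-oxotrideca-3,11-dien-1-yl]-6-(triisopropylsilyloxy)chroman
Conditions: SmI2 (2.5 equiv), THF/MeOH, −78 °C
Reagents that add atoms: none
Why: Reductive desulfonylation of a β-keto sulfone by electron transfer from samarium diiodide gives a samarium enolate across C9'–C10' that methanol protonates at C10' (kinetic α-protonation), so the β,γ-alkene stays out of conjugation and C8', which is never enolised, is kept.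

Step 14
Reactants: 18 (2R)-2,8-dimethyl-2-[(3E,8S)-4,8,12-trimethyl-9-oxotrideca-3,11-dien-1-yl]-6-(triisopropylsilyloxy)chroman
Product: 19 (2R)-2,8-dimethyl-2-[(3E,8S)-4,8,12-trimethyl-9-oxotrideca-3,11-dien-1-yl]chroman-6-ol (CNP0280076.1)
Conditions: tetrabutylammonium fluoride, AcOH (1:1), THF, 0 °C
Reagents that add atoms: none
Why: Fluoride cleavage of the aryl silyl ether, buffered with acetic acid so that C8' does not epimerise and the β,γ-unsaturated ketone does not move into conjugation.

**Compound list**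

1 | 2-methylhydroquinone | Cc1cc(O)ccc1O | starting material
2 | 2-methyl-4-(triisopropylsilyloxy)phenol | Cc1cc(O[Si](C(C)C)(C(C)C)C(C)C)ccc1O | intermediate
3 | 2-hydroxy-3-methyl-5-(triisopropylsilyloxy)benzaldehyde | O=Cc1cc(O[Si](C(C)C)(C(C)C)C(C)C)cc(C)c1O | intermediate
4 | (2E,6E)-farnesol | CC(C)=CCC/C(C)=C/CC/C(C)=C/CO | starting material
5 | (2E,6E)-farnesyl methyl carbonate | CC(C)=CCC/C(C)=C/CC/C(C)=C/COC(=O)OC | intermediate
6 | 3-methyl-5-(triisopropylsilyloxy)-2-{[(3R,6E)-3,7,11-trimethyldodeca-1,6,10-trien-3-yl]oxy}benzaldehyde | O=Cc1cc(O[Si](C(C)C)(C(C)C)C(C)C)cc(C)c1O[C@@](C)(C=C)CC/C=C(\C)CCC=C(C)C | intermediate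
7 | 2-methyl-4-(triisopropylsilyloxy)-1-{[(3R,6E)-3,7,11-trimethyldodeca-1,6,10-trien-3-yl]oxy}-6-vinylbenzene (metathesis precursor) | C=Cc1cc(O[Si](C(C)C)(C(C)C)C(C)C)cc(C)c1O[C@@](C)(C=C)CC/C=C(\C)CCC=C(C)C | intermediate
8 | (2R)-2-[(3E)-4,8-dimethylnona-3,7-dien-1-yl]-2,8-dimethyl-6-(triisopropylsilyloxy)-2H-chromene (metathesis product) | CC(C)=CCC/C(C)=C/CC[C@]1(C)C=Cc2cc(O[Si](C(C)C)(C(C)C)C(C)C)cc(C)c2O1 | intermediate
9 | (2R)-2-[(3E)-4,8-dimethylnona-3,7-dien-1-yl]-2,8-dimethyl-6-(triisopropylsilyloxy)chroman | CC(C)=CCC/C(C)=C/CC[C@]1(C)CCc2cc(O[Si](C(C)C)(C(C)C)C(C)C)cc(C)c2O1 | intermediate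
10 | (2E,6E)-9-[(2R)-2,8-dimethyl-6-(triisopropylsilyloxy)chroman-2-yl]-2,6-dimethylnona-2,6-dien-1-ol | OC/C(C)=C/CC/C(C)=C/CC[C@]1(C)CCc2cc(O[Si](C(C)C)(C(C)C)C(C)C)cc(C)c2O1 | intermediate (not isolated)
11 | (2E,6E)-9-[(2R)-2,8-dimethyl-6-(triisopropylsilyloxy)chroman-2-yl]-2,6-dimethylnona-2,6-dienal | O=C/C(C)=C/CC/C(C)=C/CC[C@]1(C)CCc2cc(O[Si](C(C)C)(C(C)C)C(C)C)cc(C)c2O1 | intermediate
12 | (2E,6E)-9-[(2R)-2,8-dimethyl-6-(triisopropylsilyloxy)chroman-2-yl]-2,6-dimethylnona-2,6-dienoic acid | OC(=O)/C(C)=C/CC/C(C)=C/CC[C@]1(C)CCc2cc(O[Si](C(C)C)(C(C)C)C(C)C)cc(C)c2O1 | intermediate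
13 | (2S,6E)-9-[(2R)-2,8-dimethyl-6-(triisopropylsilyloxy)chroman-2-yl]-2,6-dimethylnon-6-enoic acid | OC(=O)[C@@H](C)CCC/C(C)=C/CC[C@]1(C)CCc2cc(O[Si](C(C)C)(C(C)C)C(C)C)cc(C)c2O1 | intermediate
14 | 1-{(2S,6E)-9-[(2R)-2,8-dimethyl-6-(triisopropylsilyloxy)chroman-2-yl]-2,6-dimethylnon-6-enoyl}imidazole | O=C(n1ccnc1)[C@@H](C)CCC/C(C)=C/CC[C@]2(C)CCc3cc(O[Si](C(C)C)(C(C)C)C(C)C)cc(C)c3O2 | intermediate (not isolated)
15 | (2S,6E)-9-[(2R)-2,8-dimethyl-6-(triisopropylsilyloxy)chroman-2-yl]-N-methoxy-N,2,6-trimethylnon-6-enamide | CON(C)C(=O)[C@@H](C)CCC/C(C)=C/CC[C@]1(C)CCc2cc(O[Si](C(C)C)(C(C)C)C(C)C)cc(C)c2O1 | intermediate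
16 | 3-methylbut-2-enyl phenyl sulfone | CC(C)=CCS(=O)(=O)c1ccccc1 | starting material
17 | (2R)-2,8-dimethyl-2-[(3E,8S)-4,8,12-trimethyl-9-oxo-10-(phenylsulfonyl)trideca-3,11-dien-1-yl]-6-(triisopropylsilyloxy)chroman | CC(C)=CC(C(=O)[C@@H](C)CCC/C(C)=C/CC[C@]1(C)CCc2cc(O[Si](C(C)C)(C(C)C)C(C)C)cc(C)c2O1)S(=O)(=O)c3ccccc3 | intermediate
18 | (2R)-2,8-dimethyl-2-[(3E,8S)-4,8,12-trimethyl-9-oxotrideca-3,11-dien-1-yl]-6-(triisopropylsilyloxy)chroman | CC(C)=CCC(=O)[C@@H](C)CCC/C(C)=C/CC[C@]1(C)CCc2cc(O[Si](C(C)C)(C(C)C)C(C)C)cc(C)c2O1 | intermediate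
19 | (2R)-2,8-dimethyl-2-[(3E,8S)-4,8,12-trimethyl-9-oxotrideca-3,11-dien-1-yl]chroman-6-ol | CC(C)=CCC(=O)[C@@H](C)CCC/C(C)=C/CC[C@]1(C)CCc2cc(O)cc(C)c2O1 | target

**Count**

Total steps: 14. Longest linear sequence: 13 steps (1 → 19 through steps 1, 2 and 4–14); the farnesol branch joins at step 4 after one step.

**Steps most likely to fail**

1. Step 4. The phenoxide is flanked by two ortho substituents and hydrogen-bonded to the formyl group, so its attack on the tertiary allyl terminus may be slow. Re-ionisation of the product could then let the linear, achiral ether build up, and facial discrimination could be incomplete.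
Fallback (sets out from 4, comes back at 7): the C2 configuration is taken from a Sharpless asymmetric epoxidation and the aryl–oxygen bond is made with reversed polarity. Epoxidation of 4 (Ti(OiPr)4, D-(−)-diethyl tartrate, t-BuOOH, 4 Å sieves, CH2Cl2, −20 °C) should give (2R,3R)-2,3-epoxyfarnesol F1. Iodination (PPh3, I2, imidazole) gives the epoxy iodide F2, and zinc dust in ethanol should open it reductively to (R)-nerolidol F3, the epoxide C3–O bond and its configuration being kept. The potassium alkoxide of F3 (KN(SiMe3)2, THF/DMF, 0 °C) should displace fluoride from commercial 5-bromo-2-fluoro-3-methylbenzaldehyde (nucleophilic aromatic substitution activated by the ortho-formyl group, no bond to the stereocentre broken) to give the bromo aldehyde ether F4. Wittig methylenation gives the bromostyrene ether F5. Bromine–lithium exchange (n-BuLi, THF, −78 °C) and B(OMe)3 give the arylboronate F6, which is oxidised in the same flask (H2O2, NaOH) to the phenol F7. Silylation (TIPSCl, imidazole) returns 7.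

2. Step 8. The ene reaction may also occur at the allylic positions of the internal C3'=C4' alkene (above all the C5' methylene), and conversion may stall, giving poor site selectivity at a late stage.
Fallback (sets out from 9, comes back at 11): cross-metathesis of the terminal isopropylidene group with methacrolein, using the second-generation Hoveyda–Grubbs catalyst (H2IMes)Cl2Ru=CH(C6H4-2-OiPr) in CH2Cl2 at 40 °C. This exchanges the CMe2 terminus for the C(Me)CHO terminus and should give the E-enal 11 directly with loss of isobutene; the more hindered internal trisubstituted alkene is expected to react more slowly. No new compound lies on this way (F0).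

3. Step 12. Addition of the stabilised carbanion to the α-branched amide may be sluggish, which would give time for deprotonation at C8' (epimerisation) or for reaction of the allyl anion at its γ-carbon.
Fallback (sets out from 15, comes back at 18): the prenyl unit is added to an aldehyde instead of an amide. Reduction of 15 (LiAlH4, THF, −78 °C) should give the (S)-2-methyl aldehyde F8. Prenylbarium chloride Me2C=CHCH2BaCl (from BaI2, lithium biphenylide and prenyl chloride, THF, −78 °C), which reacts at its α-carbon, should give the homoallylic alcohol F9 as a mixture of C9' epimers. Oxidation with Dess–Martin periodinane buffered with NaHCO3 returns 18, so that steps 12 and 13 are both replaced.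

**Further compounds**

F1 | step 4 | (2R,3R)-2,3-epoxyfarnesol | OC[C@H]1O[C@]1(C)CC/C=C(\C)CCC=C(C)C
F2 | step 4 | epoxy iodide from F1 (1-iodo-2,3-epoxy-3,7,11-trimethyldodeca-6,10-diene, same spatial arrangement as F1) | IC[C@H]1O[C@]1(C)CC/C=C(\C)CCC=C(C)C
F3 | step 4 | (R)-(E)-nerolidol | C=C[C@](C)(O)CC/C=C(\C)CCC=C(C)C
F4 | step 4 | 5-bromo-3-methyl-2-{[(3R,6E)-3,7,11-trimethyldodeca-1,6,10-trien-3-yl]oxy}benzaldehyde | O=Cc1cc(Br)cc(C)c1O[C@@](C)(C=C)CC/C=C(\C)CCC=C(C)C
F5 | step 4 | 4-bromo-2-methyl-1-{[(3R,6E)-3,7,11-trimethyldodeca-1,6,10-trien-3-yl]oxy}-6-vinylbenzene | C=Cc1cc(Br)cc(C)c1O[C@@](C)(C=C)CC/C=C(\C)CCC=C(C)C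
F6 | step 4 | dimethyl (3-methyl-4-{[(3R,6E)-3,7,11-trimethyldodeca-1,6,10-trien-3-yl]oxy}-5-vinylphenyl)boronate | C=Cc1cc(B(OC)OC)cc(C)c1O[C@@](C)(C=C)CC/C=C(\C)CCC=C(C)C
F7 | step 4 | 3-methyl-4-{[(3R,6E)-3,7,11-trimethyldodeca-1,6,10-trien-3-yl]oxy}-5-vinylphenol | C=Cc1cc(O)cc(C)c1O[C@@](C)(C=C)CC/C=C(\C)CCC=C(C)C
F0 | step 8 | none | none
F8 | step 12 | (2S,6E)-9-[(2R)-2,8-dimethyl-6-(triisopropylsilyloxy)chroman-2-yl]-2,6-dimethylnon-6-enal | O=C[C@@H](C)CCC/C(C)=C/CC[C@]1(C)CCc2cc(O[Si](C(C)C)(C(C)C)C(C)C)cc(C)c2O1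
F9 | step 12 | (2R)-2-[(3E,8S)-9-hydroxy-4,8,12-trimethyltrideca-3,11-dien-1-yl]-2,8-dimethyl-6-(triisopropylsilyloxy)chroman | CC(C)=CCC(O)[C@@H](C)CCC/C(C)=C/CC[C@]1(C)CCc2cc(O[Si](C(C)C)(C(C)C)C(C)C)cc(C)c2O1
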